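**Plan**
- Numbering: benzofuran numbering (O1, aryl-bearing C2, C3 with its CH2OH, C3a/C7a); ring A is the fused benzene ring, ring B the 4-hydroxy-3,5-dimethoxyphenyl group on C2.
- Retrosynthesis: cut the C3–C3a bond together with the CH2–O bond, then the O1–C2 bond, then the C=C bond of a ring B cinnamyl unit.
- Enabling feature: C3 and the CH2OH carbon are the two carbons of a vinyl group on C2. C2 is then an allylic, benzylic ether carbon on the ring A oxygen, and C3a, ortho to that oxygen, can carry iodine as a radical precursor.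
- Forward: iodinated methyl dihydroferulate (ring A) and a silyl-protected sinapyl methyl carbonate (ring B, from syringaldehyde) are joined at O1–C2 by iridium-catalysed branched-selective allylic etherification. The dihydrofuran ring then closes by 5-exo aryl radical cyclization with nitroxide capture; N–O cleavage and desilylation finish.
- Stereochemistry: C2 (S) comes from the chiral phosphoramidite ligand in the allylic etherification; C3 (R) comes from C2 during ring closure (trans).

Key step: step 7

Assumption: with ligand L = O,O'-(1,1'-binaphthyl-2,2'-diyl) N,N-bis(1-phenylethyl)phosphoramidite, the (Sa,Sc,Sc) enantiomer is taken to give the (S)-ether from an (E)-cinnamyl-type carbonate; if the sense is the reverse, (Ra,Rc,Rc)-L is used and nothing else changes.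

**Route**

Step 1
Reactants: 1 methyl 3-(4-hydroxy-3-methoxyphenyl)propanoate (methyl dihydroferulate)
Product: 2 methyl 3-(4-hydroxy-3-iodo-5-methoxyphenyl)propanoate
Conditions: I2 (1.05 equiv), NaHCO3, THF–H2O, 0 °C to rt
Reagents that add atoms: iodine, II
Why: Electrophilic aromatic iodination through the phenoxide goes to the only free position ortho to the phenolic oxygen (the para position carries the side chain), and bicarbonate is too mild to touch the methyl ester.

Step 2
Reactants: 3 syringaldehyde (4-hydroxy-3,5-dimethoxybenzaldehyde)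
Product: 4 3,5-dimethoxy-4-(triisopropylsilyloxy)benzaldehyde
Conditions: i-Pr3SiCl, imidazole, DMF, rt
Reagents that add atoms: triisopropylsilyl chloride, CC(C)[Si](Cl)(C(C)C)C(C)C
Why: Imidazole-promoted silylation of the acidic phenol gives a bulky silyl ether that should withstand ylide, hydride, aryloxide, methoxide, tin radical and warm aqueous acetic acid conditions and that donates less electron density into ring B than a free phenol would.

Step 3
Reactants: 4 3,5-dimethoxy-4-(triisopropylsilyloxy)benzaldehyde
Product: 5 methyl (E)-3-[3,5-dimethoxy-4-(triisopropylsilyloxy)phenyl]prop-2-enoate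
Conditions: Ph3P=CHCO2Me, toluene, 90 °C
Reagents that add atoms: methyl (triphenylphosphoranylidene)acetate, COC(=O)C=P(c1ccccc1)(c1ccccc1)c1ccccc1
Why: Wittig olefination with a stabilized ylide should give the (E)-cinnamate under neutral conditions that spare the aryl silyl ether.

Step 4
Reactants: 5 methyl (E)-3-[3,5-dimethoxy-4-(triisopropylsilyloxy)phenyl]prop-2-enoate
Product: 7 (E)-3-[3,5-dimethoxy-4-(triisopropylsilyloxy)phenyl]prop-2-en-1-ol, via enal 6 (not isolated)
Conditions: i-Bu2AlH (2.5 equiv), CH2Cl2, −78 °C; aq. potassium sodium tartrate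
Reagents that add atoms: none
Why: i-Bu2AlH reduces the unsaturated ester in 1,2-fashion through the enal to the allylic alcohol at low temperature without touching the alkene or the silyl ether.

Step 5
Reactants: 7 (E)-3-[3,5-dimethoxy-4-(triisopropylsilyloxy)phenyl]prop-2-en-1-ol
Product: 8 (E)-3-[3,5-dimethoxy-4-(triisopropylsilyloxy)phenyl]prop-2-enyl methyl carbonate
Conditions: ClCO2Me, pyridine, CH2Cl2, 0 °C
Reagents that add atoms: methyl chloroformate, COC(=O)Cl
Why: Acylation of the primary allylic alcohol with a chloroformate installs the methyl carbonate leaving group used in iridium-catalysed allylic substitution, and the methoxide it later releases can only exchange degenerately with the methyl ester on ring A.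

Step 6
Reactants: 2 methyl 3-(4-hydroxy-3-iodo-5-methoxyphenyl)propanoate; 8 (E)-3-[3,5-dimethoxy-4-(triisopropylsilyloxy)phenyl]prop-2-enyl methyl carbonate
Product: 10 methyl 3-{3-iodo-5-methoxy-4-[(1S)-1-(3,5-dimethoxy-4-triisopropylsilyloxyphenyl)prop-2-enyloxy]phenyl}propanoate, via lithium aryloxide 9 (not isolated)
Conditions: 2 (1.3 equiv), LiN(SiMe3)2 (1.3 equiv), THF, 0 °C; then 8, [Ir(cod)Cl]2 (2 mol%), (Sa,Sc,Sc)-L (4 mol%, pre-activated with n-PrNH2), THF, rt to 50 °C
Reagents that add atoms: none
Why: Iridium-catalysed enantioselective allylic etherification, in which the cyclometalated monovalent iridium species formed from [Ir(cod)Cl]2 and L ionizes the linear carbonate to a trivalent iridium allyl complex and the aryloxide attacks the aryl-substituted terminus on the face away from the metal, so that the branched ether forms and the ligand fixes the (S) configuration at the future C2.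

Step 7
Reactants: 10 methyl 3-{3-iodo-5-methoxy-4-[(1S)-1-(3,5-dimethoxy-4-triisopropylsilyloxyphenyl)prop-2-enyloxy]phenyl}propanoate; 11 2,2,6,6-tetramethylpiperidin-1-oxyl (TEMPO)
Product: 12 methyl 3-[(2S,3R)-2-[3,5-dimethoxy-4-(triisopropylsilyloxy)phenyl]-7-methoxy-3-[(2,2,6,6-tetramethylpiperidin-1-yl)oxymethyl]-2,3-dihydro-1-benzofuran-5-yl]propanoate
Conditions: Bu3SnH (4 equiv, in portions), TEMPO (6 equiv), benzene (0.02 M in 10), 70 °C
Reagents that add atoms: TEMPO (compound 11), CC1(C)CCCC(C)(C)N1[O]
Why: TEMPO abstracts hydrogen from Bu3SnH, the Bu3Sn radical takes iodine from ring A, the sigma aryl radical at C3a adds to the internal vinyl carbon (C3–C3a bond) and the exocyclic primary radical couples with TEMPO at oxygen (CH2–O bond). The closest known reaction type is the tin hydride mediated aryl radical–alkene cyclization of 2-iodoaryl allyl ethers and N-allyl anilines with nitroxide capture. The dihydrofuran ring closes in the 5-exo-trig mode, which for a 2-(allyloxy)phenyl radical is far faster than bimolecular capture of the aryl radical by nitroxide or Bu3SnH at these concentrations and is preferred over 6-endo closure. The new C3 stereocentre is controlled by the existing C2 centre: in the envelope-like transition state the C2 aryl group lies pseudo-equatorial and the alkene CH2 terminus turns away from it, which should give the trans (2S,3R) product. The step needs chemoselectivity (ring closure before any capture, then nitroxide capture of the primary radical before Sn–H reduction), secured by the intramolecular rate and the nitroxide excess, and trans diastereoselectivity, secured by the bulky C2 substituent. The neutral, non-ionizing medium leaves the allylic, benzylic C2–O1 bond, the ester and the silyl ether untouched.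

Step 8
Reactants: 12 methyl 3-[(2S,3R)-2-[3,5-dimethoxy-4-(triisopropylsilyloxy)phenyl]-7-methoxy-3-[(2,2,6,6-tetramethylpiperidin-1-yl)oxymethyl]-2,3-dihydro-1-benzofuran-5-yl]propanoate
Product: 13 methyl 3-[(2S,3R)-2-[3,5-dimethoxy-4-(triisopropylsilyloxy)phenyl]-3-(hydroxymethyl)-7-methoxy-2,3-dihydro-1-benzofuran-5-yl]propanoate
Conditions: Zn dust, AcOH–THF–H2O (3:1:1), 50 °C
Reagents that add atoms: none
Why: Reductive N–O cleavage of a tetramethylpiperidinyl alkyl ether by zinc in aqueous acetic acid is the standard way to unmask the alcohol from a nitroxide adduct and should not touch C2, C3, the ester or the aryl silyl ether.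

Step 9
Reactants: 13 methyl 3-[(2S,3R)-2-[3,5-dimethoxy-4-(triisopropylsilyloxy)phenyl]-3-(hydroxymethyl)-7-methoxy-2,3-dihydro-1-benzofuran-5-yl]propanoate
Product: 14 methyl 3-[(2S,3R)-2-(4-hydroxy-3,5-dimethoxyphenyl)-3-(hydroxymethyl)-7-methoxy-2,3-dihydro-1-benzofuran-5-yl]propanoate
Conditions: n-Bu4NF, AcOH (1:1), THF, 0 °C
Reagents that add atoms: none
Why: Fluoride-mediated desilylation of the aryl silyl ether, buffered with acetic acid so that the liberated para-hydroxyphenyl group stays protonated and cannot expel the C2–O1 aryloxide as a quinone methide, should leave both stereocentres as set.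

**Compound list**
1 | methyl 3-(4-hydroxy-3-methoxyphenyl)propanoate (methyl dihydroferulate) | COC(=O)CCc1ccc(O)c(OC)c1 | starting material
2 | methyl 3-(4-hydroxy-3-iodo-5-methoxyphenyl)propanoate | COC(=O)CCc1cc(I)c(O)c(OC)c1 | intermediate
3 | syringaldehyde (4-hydroxy-3,5-dimethoxybenzaldehyde) | COc1cc(C=O)cc(OC)c1O | starting material
4 | 3,5-dimethoxy-4-(triisopropylsilyloxy)benzaldehyde | COc1cc(C=O)cc(OC)c1O[Si](C(C)C)(C(C)C)C(C)C | intermediate
5 | methyl (E)-3-[3,5-dimethoxy-4-(triisopropylsilyloxy)phenyl]prop-2-enoate | COC(=O)/C=C/c1cc(OC)c(O[Si](C(C)C)(C(C)C)C(C)C)c(OC)c1 | intermediate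
6 | (E)-3-[3,5-dimethoxy-4-(triisopropylsilyloxy)phenyl]prop-2-enal (not isolated) | O=C/C=C/c1cc(OC)c(O[Si](C(C)C)(C(C)C)C(C)C)c(OC)c1 | intermediate
7 | (E)-3-[3,5-dimethoxy-4-(triisopropylsilyloxy)phenyl]prop-2-en-1-ol | OC/C=C/c1cc(OC)c(O[Si](C(C)C)(C(C)C)C(C)C)c(OC)c1 | intermediate
8 | (E)-3-[3,5-dimethoxy-4-(triisopropylsilyloxy)phenyl]prop-2-enyl methyl carbonate | COC(=O)OC/C=C/c1cc(OC)c(O[Si](C(C)C)(C(C)C)C(C)C)c(OC)c1 | intermediate
9 | lithium 2-iodo-6-methoxy-4-(3-methoxy-3-oxopropyl)phenolate (not isolated) | [Li+].COC(=O)CCc1cc(I)c([O-])c(OC)c1 | intermediate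
10 | methyl 3-{3-iodo-5-methoxy-4-[(1S)-1-(3,5-dimethoxy-4-triisopropylsilyloxyphenyl)prop-2-enyloxy]phenyl}propanoate | COC(=O)CCc1cc(OC)c(O[C@@H](C=C)c2cc(OC)c(O[Si](C(C)C)(C(C)C)C(C)C)c(OC)c2)c(I)c1 | intermediate
11 | 2,2,6,6-tetramethylpiperidin-1-oxyl (TEMPO) | CC1(C)CCCC(C)(C)N1[O] | starting material
12 | methyl 3-[(2S,3R)-2-[3,5-dimethoxy-4-(triisopropylsilyloxy)phenyl]-7-methoxy-3-[(2,2,6,6-tetramethylpiperidin-1-yl)oxymethyl]-2,3-dihydro-1-benzofuran-5-yl]propanoate | COC(=O)CCc1cc(OC)c2c(c1)[C@H](CON1C(C)(C)CCCC1(C)C)[C@@H](c1cc(OC)c(O[Si](C(C)C)(C(C)C)C(C)C)c(OC)c1)O2 | intermediate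
13 | methyl 3-[(2S,3R)-2-[3,5-dimethoxy-4-(triisopropylsilyloxy)phenyl]-3-(hydroxymethyl)-7-methoxy-2,3-dihydro-1-benzofuran-5-yl]propanoate | COC(=O)CCc1cc(OC)c2c(c1)[C@H](CO)[C@@H](c1cc(OC)c(O[Si](C(C)C)(C(C)C)C(C)C)c(OC)c1)O2 | intermediate
14 | methyl 3-[(2S,3R)-2-(4-hydroxy-3,5-dimethoxyphenyl)-3-(hydroxymethyl)-7-methoxy-2,3-dihydro-1-benzofuran-5-yl]propanoate | COC(=O)CCc1cc(OC)c2c(c1)[C@H](CO)[C@@H](c1cc(OC)c(O)c(OC)c1)O2 | target

**Count**
Total steps: 9. Longest linear sequence: 8 steps (3 to 14, steps 2–9); the ring A branch from 1 is 5 steps.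

**Steps most likely to fail**

Step 6. The doubly ortho-substituted aryloxide may attack slowly, and the product, an allylic and benzylic aryl ether, may be re-ionized at iridium, which would erode branched selectivity and enantiomeric purity. Fallback: an enantiospecific rhodium-catalysed etherification of a preformed chiral branched carbonate, setting out from 4 and returning at 10.
- CH2=CHMgBr (THF, −78 °C) should add to 4 to give racemic 1-[3,5-dimethoxy-4-(triisopropylsilyloxy)phenyl]prop-2-en-1-ol F1.
- Acylation with vinyl acetate catalysed by Candida antarctica lipase B is expected to consume the (R)-alcohol as (1R)-1-[3,5-dimethoxy-4-(triisopropylsilyloxy)phenyl]prop-2-enyl acetate F3 and to leave (1S)-1-[3,5-dimethoxy-4-(triisopropylsilyloxy)phenyl]prop-2-en-1-ol F2.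
- ClCO2Me/pyridine converts the latter into (1S)-1-[3,5-dimethoxy-4-(triisopropylsilyloxy)phenyl]prop-2-enyl methyl carbonate F4.
- RhCl(PPh3)3 modified with P(OMe)3 (THF, 0 °C to rt) then couples this carbonate with aryloxide 9, made from 2 and LiN(SiMe3)2 as before. Substitution at the carbon that carried the leaving group with net retention should give 10.

Step 7. The aryl radical may be captured by nitroxide or Bu3SnH before ring closure, the chain may be retarded by the large nitroxide excess, or facial discrimination at C3 may be insufficient at 70 °C. Fallback: an oxygenative radical cyclization with O2 as the trap, setting out from 10 and returning at 13, so that step 8 is skipped.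
- Bu3SnH is added slowly to 10 in toluene at 0 °C to rt under a stream of dry air.
- Dissolved O2 is too dilute to intercept the aryl radical before 5-exo closure but should capture the cyclized primary radical, giving methyl 3-[(2S,3R)-2-[3,5-dimethoxy-4-(triisopropylsilyloxy)phenyl]-3-(hydroperoxymethyl)-7-methoxy-2,3-dihydro-1-benzofuran-5-yl]propanoate F5.
- PPh3 reduces this hydroperoxide in the same flask to 13; the lower temperature should also favour the trans isomer.

Step 8. Reduction of the hindered N–O bond may be sluggish and force higher temperature, at which acid-promoted ionization of the benzylic C2–O1 bond (epimerization, solvolysis) or loss of the silyl ether could set in. Fallback: oxidative fragmentation in place of reduction, setting out from 12 and returning at 13.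
- mCPBA (CH2Cl2, 0 °C) oxidizes the alkoxyamine nitrogen, and the N-oxide should fragment by syn-elimination to methyl 3-[(2S,3S)-2-[3,5-dimethoxy-4-(triisopropylsilyloxy)phenyl]-3-formyl-7-methoxy-2,3-dihydro-1-benzofuran-5-yl]propanoate F6.
- The aldehyde is reduced at once with NaBH4 (MeOH, −20 °C) to 13, before the C3 centre next to the formyl group can enolize.

**Further compounds**
F1 | step 6 | racemic 1-[3,5-dimethoxy-4-(triisopropylsilyloxy)phenyl]prop-2-en-1-ol | OC(C=C)c1cc(OC)c(O[Si](C(C)C)(C(C)C)C(C)C)c(OC)c1
F2 | step 6 | (1S)-1-[3,5-dimethoxy-4-(triisopropylsilyloxy)phenyl]prop-2-en-1-ol | O[C@@H](C=C)c1cc(OC)c(O[Si](C(C)C)(C(C)C)C(C)C)c(OC)c1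
F3 | step 6 | (1R)-1-[3,5-dimethoxy-4-(triisopropylsilyloxy)phenyl]prop-2-enyl acetate | CC(=O)O[C@H](C=C)c1cc(OC)c(O[Si](C(C)C)(C(C)C)C(C)C)c(OC)c1
F4 | step 6 | (1S)-1-[3,5-dimethoxy-4-(triisopropylsilyloxy)phenyl]prop-2-enyl methyl carbonate | COC(=O)O[C@@H](C=C)c1cc(OC)c(O[Si](C(C)C)(C(C)C)C(C)C)c(OC)c1
F5 | step 7 | methyl 3-[(2S,3R)-2-[3,5-dimethoxy-4-(triisopropylsilyloxy)phenyl]-3-(hydroperoxymethyl)-7-methoxy-2,3-dihydro-1-benzofuran-5-yl]propanoate | COC(=O)CCc1cc(OC)c2c(c1)[C@H](COO)[C@@H](c1cc(OC)c(O[Si](C(C)C)(C(C)C)C(C)C)c(OC)c1)O2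
F6 | step 8 | methyl 3-[(2S,3S)-2-[3,5-dimethoxy-4-(triisopropylsilyloxy)phenyl]-3-formyl-7-methoxy-2,3-dihydro-1-benzofuran-5-yl]propanoate | COC(=O)CCc1cc(OC)c2c(c1)[C@H](C=O)[C@@H](c1cc(OC)c(O[Si](C(C)C)(C(C)C)C(C)C)c(OC)c1)O2
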